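**Strategy**

The chromone is disconnected at O1–C8a, C4–C4a and O1–C2. The feature exploited is that ring A carries the ring oxygen (at C8a) and the C4 carbonyl (at C4a) on adjacent carbons, with the C5 oxygen beside C4a. A ring-A aryne (C4a≡C8a), released from an ortho-silyl aryl triflate carrying MOM-protected C5 and C7 oxygens and the C6 methyl, inserts into the C–O bond of 2,3-dimethoxy-3-(4-methoxyphenyl)acrylic acid; the phenoxide formed then displaces the β-methoxy group, so ring C with its 2-aryl and 3-methoxy substituents is assembled in one operation. C8 is left as C–H to keep the aryne polarised by one flanking oxygen and is methoxylated afterwards.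

Key step: step 8

**Remarks**

- Atom labels (C2, C4a, C8a and so on) follow the chromone numbering of the target.
- Protecting groups: the two ring-A phenols are carried as MOM ethers. Benzyl ethers would offer six unhindered aryl C–H bonds to the iridium catalyst in step 2, whereas MOM ethers offer none. MOM ethers also tolerate base, organolithium and fluoride, and are removed without hydrogenation.
- Assumption: the enol ether in 13, 14, 16 and F1 is drawn as the E isomer. Either geometry or a mixture would serve, because the geometry is erased when ring C closes.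

**Route**

Step 1
Reactants: 1 2-methylresorcinol
Product: 2 1,3-bis(methoxymethoxy)-2-methylbenzene
Conditions: MOMCl (2.5 equiv), iPr2NEt (3 equiv), CH2Cl2, 0 °C → rt
Reagents that add atoms: chloromethyl methyl ether, COCCl
Why: Double O-alkylation of the phenols by the reactive α-chloro ether (Williamson-type acetal formation) should be straightforward and installs groups with no aryl C–H bond to interfere in step 2.

Step 2
Reactants: 2 1,3-bis(methoxymethoxy)-2-methylbenzene
Product: 4 3,5-bis(methoxymethoxy)-4-methylphenol, via aryl pinacol boronate 3 (not isolated)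
Conditions: [Ir(OMe)(cod)]2 (1.5 mol%), 4,4'-di-tert-butyl-2,2'-bipyridine (3 mol%), B2pin2 (1.0 equiv), THF, 80 °C; then 30% H2O2, aq NaOH, 0 °C
Reagents that add atoms: bis(pinacolato)diboron, CC1(C)OB(OC1(C)C)B1OC(C)(C)C(C)(C)O1 (boron of intermediate 3 only); hydrogen peroxide, OO
Why: Sterically controlled iridium-catalysed C–H borylation should occur only at C5 of 2, the one ring C–H without an ortho substituent, and alkaline peroxide oxidation of the boronate (1,2-aryl shift from boron to oxygen) then gives the phenol in the same flask.

Step 3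
Reactants: 4 3,5-bis(methoxymethoxy)-4-methylphenol
Product: 5 2-bromo-3,5-bis(methoxymethoxy)-4-methylphenol
Conditions: NBS (1.0 equiv), CH2Cl2, −78 → 0 °C
Reagents that add atoms: N-bromosuccinimide, O=C1CCC(=O)N1Br
Why: Electrophilic aromatic bromination ortho to the free phenol should give one isomer because the two open positions are equivalent by symmetry, and one equivalent of NBS at low temperature should hold the reaction at monobromination.

Step 4
Reactants: 5 2-bromo-3,5-bis(methoxymethoxy)-4-methylphenol
Product: 9 3,5-bis(methoxymethoxy)-4-methyl-2-(trimethylsilyl)phenyl trifluoromethanesulfonate, via aryl silyl ether 6 (not isolated), via aryllithium 7 (not isolated), via lithium silylphenoxide 8 (not isolated)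
Conditions: HMDS, THF, 70 °C, then evaporation; n-BuLi (1.1 equiv), THF, −78 °C; Tf2O (1.1 equiv), −78 → 0 °C, NaHCO3 quench
Reagents that add atoms: hexamethyldisilazane, C[Si](C)(C)N[Si](C)(C)C; trifluoromethanesulfonic anhydride, O=S(=O)(OS(=O)(=O)C(F)(F)F)C(F)(F)F; n-butyllithium, [Li]CCCC (lithium of intermediates 7 and 8 only)
Why: O-silylation, bromine–lithium exchange and a 1,3 O-to-C silyl shift (retro-Brook rearrangement) place silicon on the carbon that carried bromine, and triflation of the released phenoxide gives the ortho-silyl aryl triflate, as in the standard telescoped preparation of such aryne precursors.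

Step 5
Reactants: 10 methyl methoxyacetate; 11 4-methoxybenzoyl chloride
Product: 12 methyl 2-methoxy-3-(4-methoxyphenyl)-3-oxopropanoate (racemic)
Conditions: LiN(iPr)2 (2.2 equiv), 10 (2.2 equiv), THF, −78 °C; then 11 (1.0 equiv), −78 → 0 °C; aq NH4Cl
Reagents that add atoms: none
Why: C-acylation of a preformed lithium ester enolate by an aroyl chloride (crossed Claisen-type acylation) should be clean because the enolate is formed irreversibly before the electrophile arrives and the second equivalent absorbs the acidic product proton; the new C2 stereocentre is racemic, labile and removed in step 6.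

Step 6
Reactants: 12 methyl 2-methoxy-3-(4-methoxyphenyl)-3-oxopropanoate
Product: 13 methyl (E)-2,3-dimethoxy-3-(4-methoxyphenyl)prop-2-enoate
Conditions: Cs2CO3 (1.5 equiv), Me2SO4 (1.2 equiv), DMF, 0 °C → rt
Reagents that add atoms: dimethyl sulfate, COS(=O)(=O)OC
Why: O-alkylation of the caesium enolate of an α-substituted β-keto ester by a hard electrophile in a dipolar aprotic solvent should favour the enol ether over C-methylation at the already trisubstituted carbon.

Step 7
Reactants: 13 methyl (E)-2,3-dimethoxy-3-(4-methoxyphenyl)prop-2-enoate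
Product: 14 (E)-2,3-dimethoxy-3-(4-methoxyphenyl)prop-2-enoic acid
Conditions: LiOH·H2O (3 equiv), THF/MeOH/H2O, 40 °C; then cold 1 M HCl to pH 3, 0 °C
Reagents that add atoms: lithium hydroxide (hydroxide oxygen), [Li+].[OH-]
Why: Saponification by acyl–oxygen cleavage should succeed because the β-methoxyacrylate is a vinylogous carbonate that resists conjugate attack by hydroxide, and brief cold acidification should spare the push–pull enol ether.

Step 8
Reactants: 9 3,5-bis(methoxymethoxy)-4-methyl-2-(trimethylsilyl)phenyl trifluoromethanesulfonate; 14 (E)-2,3-dimethoxy-3-(4-methoxyphenyl)prop-2-enoic acid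
Product: 17 3-methoxy-5,7-bis(methoxymethoxy)-2-(4-methoxyphenyl)-6-methyl-4H-chromen-4-one, via aryne 15 (not isolated), via hydroxyaryl ketone 16 (not isolated)
Conditions: 9 (1.5 equiv), CsF (4 equiv), THF, 125 °C, sealed tube
Reagents that add atoms: none
Why: Fluoride attacks silicon and expels triflate to give aryne 15; the caesium carboxylate of 14 adds through oxygen to C8a, the aryl anion formed at C4a attacks the ester carbonyl through a four-membered alkoxide, and C–O cleavage (an anionic Fries-type acyl shift) leaves the phenoxide of ketone 16. The closest known reaction is the fluoride-induced insertion of arynes into the C–O bond of carboxylic acids, which gives ortho-hydroxyaryl ketones and, with unsaturated acids, chromanones and flavones in the same flask. Ring C closes by 6-endo-trig conjugate addition of the C8a phenoxide to C2 of the β-methoxy enone followed by E1cB loss of methoxide, so the 2-aryl and 3-methoxy groups arrive in place. No stereocentre is formed and the enol ether geometry is erased. The step needs the carboxylate to add at C8a and not at C4a; the C5 methoxymethoxy group next to C4a polarises and distorts the aryne so that the nucleophile attacks the remote carbon and the charge develops at C4a beside the inductively withdrawing oxygen. The high temperature is chosen to favour acyl transfer over protonation of the aryl anion, and brief treatment with K2CO3 in DMF would complete ring closure should 16 persist.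

Step 9
Reactants: 17 3-methoxy-5,7-bis(methoxymethoxy)-2-(4-methoxyphenyl)-6-methyl-4H-chromen-4-one
Product: 18 8-iodo-3-methoxy-5,7-bis(methoxymethoxy)-2-(4-methoxyphenyl)-6-methyl-4H-chromen-4-one
Conditions: NIS (1.2 equiv), DMF, rt, dark
Reagents that add atoms: N-iodosuccinimide, O=C1CCC(=O)N1I
Why: Electrophilic aromatic iodination under neutral conditions spares the MOM ethers and should occur only at C8, the sole unsubstituted carbon of ring A, activated by O1 and the C7 oxygen (ortho) and the C5 oxygen (para), while ring B is deactivated by conjugation with the pyranone.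

Step 10
Reactants: 18 8-iodo-3-methoxy-5,7-bis(methoxymethoxy)-2-(4-methoxyphenyl)-6-methyl-4H-chromen-4-one
Product: 19 3,8-dimethoxy-5,7-bis(methoxymethoxy)-2-(4-methoxyphenyl)-6-methyl-4H-chromen-4-one
Conditions: NaOMe (5 equiv), CuI (0.3 equiv), MeOH–DMF, 100 °C
Reagents that add atoms: sodium methoxide, [Na+].[O-]C
Why: Ullmann-type copper-mediated C–O coupling of an aryl iodide with methoxide is established for 8-haloflavones, and with O5 blocked any reversible opening of ring C by methoxide can only reclose to the same chromone.

Step 11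
Reactants: 19 3,8-dimethoxy-5,7-bis(methoxymethoxy)-2-(4-methoxyphenyl)-6-methyl-4H-chromen-4-one
Product: 20 5,7-dihydroxy-3,8-dimethoxy-2-(4-methoxyphenyl)-6-methyl-4H-chromen-4-one
Conditions: 3 M HCl, MeOH, 50 °C
Reagents that add atoms: none
Why: Acid-catalysed acetal methanolysis should remove both MOM groups while the aryl methyl ethers, the 3-methoxy group and the chromone are inert to dilute methanolic HCl.

**Compound list**

1 | 2-methylresorcinol | Cc1c(O)cccc1O | starting material
2 | 1,3-bis(methoxymethoxy)-2-methylbenzene | COCOc1cccc(OCOC)c1C | intermediate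
3 | 2-[3,5-bis(methoxymethoxy)-4-methylphenyl]-4,4,5,5-tetramethyl-1,3,2-dioxaborolane | COCOc1cc(B2OC(C)(C)C(C)(C)O2)cc(OCOC)c1C | intermediate
4 | 3,5-bis(methoxymethoxy)-4-methylphenol | COCOc1cc(O)cc(OCOC)c1C | intermediate
5 | 2-bromo-3,5-bis(methoxymethoxy)-4-methylphenol | Oc1cc(OCOC)c(C)c(OCOC)c1Br | intermediate
6 | [2-bromo-3,5-bis(methoxymethoxy)-4-methylphenoxy]trimethylsilane | C[Si](C)(C)Oc1cc(OCOC)c(C)c(OCOC)c1Br | intermediate
7 | [2,4-bis(methoxymethoxy)-3-methyl-6-(trimethylsilyloxy)phenyl]lithium | [Li]c1c(O[Si](C)(C)C)cc(OCOC)c(C)c1OCOC | intermediate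
8 | lithium 3,5-bis(methoxymethoxy)-4-methyl-2-(trimethylsilyl)phenoxide | [Li+].[O-]c1cc(OCOC)c(C)c(OCOC)c1[Si](C)(C)C | intermediate
9 | 3,5-bis(methoxymethoxy)-4-methyl-2-(trimethylsilyl)phenyl trifluoromethanesulfonate | Cc1c(OCOC)cc(OS(=O)(=O)C(F)(F)F)c([Si](C)(C)C)c1OCOC | intermediate
10 | methyl methoxyacetate | COCC(=O)OC | starting material
11 | 4-methoxybenzoyl chloride | COc1ccc(cc1)C(Cl)=O | starting material
12 | methyl 2-methoxy-3-(4-methoxyphenyl)-3-oxopropanoate (racemic) | COC(=O)C(OC)C(=O)c1ccc(OC)cc1 | intermediate
13 | methyl (E)-2,3-dimethoxy-3-(4-methoxyphenyl)prop-2-enoate | CO/C(c1ccc(OC)cc1)=C(/OC)C(=O)OC | intermediate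
14 | (E)-2,3-dimethoxy-3-(4-methoxyphenyl)prop-2-enoic acid | CO/C(c1ccc(OC)cc1)=C(/OC)C(=O)O | intermediate
15 | 3,5-bis(methoxymethoxy)-4-methylbenzyne (1,2-didehydro) | CC1=C(OCOC)C#CC=C1OCOC | intermediate
16 | (E)-1-[6-hydroxy-2,4-bis(methoxymethoxy)-3-methylphenyl]-2,3-dimethoxy-3-(4-methoxyphenyl)prop-2-en-1-one (present as its caesium phenoxide) | CO/C(c1ccc(OC)cc1)=C(/OC)C(=O)c1c(O)cc(OCOC)c(C)c1OCOC | intermediate
17 | 3-methoxy-5,7-bis(methoxymethoxy)-2-(4-methoxyphenyl)-6-methyl-4H-chromen-4-one | COc1ccc(-c2oc3cc(OCOC)c(C)c(OCOC)c3c(=O)c2OC)cc1 | intermediate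
18 | 8-iodo-3-methoxy-5,7-bis(methoxymethoxy)-2-(4-methoxyphenyl)-6-methyl-4H-chromen-4-one | COc1ccc(-c2oc3c(I)c(OCOC)c(C)c(OCOC)c3c(=O)c2OC)cc1 | intermediate
19 | 3,8-dimethoxy-5,7-bis(methoxymethoxy)-2-(4-methoxyphenyl)-6-methyl-4H-chromen-4-one | COc1ccc(-c2oc3c(OC)c(OCOC)c(C)c(OCOC)c3c(=O)c2OC)cc1 | intermediate
20 | 5,7-dihydroxy-3,8-dimethoxy-2-(4-methoxyphenyl)-6-methyl-4H-chromen-4-one | COc1ccc(-c2oc3c(OC)c(O)c(C)c(O)c3c(=O)c2OC)cc1 | target

**Step count**

Total steps: 11. Longest linear sequence: 8 steps (steps 1, 2, 3, 4, 8, 9, 10, 11); the acid branch (steps 5–7) joins at step 8.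

**Steps most likely to fail**

1. Step 8. The aryl anion formed after carboxylate addition may be protonated faster than it transfers the hindered acyl group, so that only the aryl ester forms; regiocontrol of the addition may also be incomplete. Fallback from bromophenol 5 and acid 14, returning at 17: esterification with DCC and DMAP in CH2Cl2 would give 2-bromo-3,5-bis(methoxymethoxy)-4-methylphenyl (E)-2,3-dimethoxy-3-(4-methoxyphenyl)prop-2-enoate F1. Treatment with t-BuLi (2 equiv) in THF at −100 °C should effect bromine–lithium exchange at the future C4a with no proton source present. The aryllithium should then undergo the known exchange-triggered anionic Fries acyl shift to the lithium phenoxide of 16, which closes to 17 on warming. The position of bromine fixes the regiochemistry.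

2. Step 10. Coupling at the doubly ortho-substituted C8 may be slow, with protodeiodination or attack of methoxide on the chromone competing. Fallback from iodide 18, returning at 19: Miyaura borylation (PdCl2(dppf), B2pin2, KOAc, dioxane, 90 °C) would give 3-methoxy-5,7-bis(methoxymethoxy)-2-(4-methoxyphenyl)-6-methyl-8-(4,4,5,5-tetramethyl-1,3,2-dioxaborolan-2-yl)-4H-chromen-4-one F2. Oxidation with NaBO3·4H2O in THF/H2O would give 8-hydroxy-3-methoxy-5,7-bis(methoxymethoxy)-2-(4-methoxyphenyl)-6-methyl-4H-chromen-4-one F3, and O-methylation with MeI and K2CO3 in acetone returns 19.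

3. Step 6. C-methylation of the ambident enolate may compete and give the quaternary α-methyl keto ester. Fallback from keto ester 12, returning at 13: ketalisation with HC(OMe)3 and catalytic TsOH in MeOH would give methyl 2,3,3-trimethoxy-3-(4-methoxyphenyl)propanoate F4 (racemic). Elimination of methanol with Me3SiOTf and iPr2NEt in CH2Cl2 (ketal to enol ether) then returns 13 with no carbon electrophile present.

**Further compounds**

F1 | step 8 | 2-bromo-3,5-bis(methoxymethoxy)-4-methylphenyl (E)-2,3-dimethoxy-3-(4-methoxyphenyl)prop-2-enoate | CO/C(c1ccc(OC)cc1)=C(/OC)C(=O)Oc1cc(OCOC)c(C)c(OCOC)c1Br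
F2 | step 10 | 3-methoxy-5,7-bis(methoxymethoxy)-2-(4-methoxyphenyl)-6-methyl-8-(4,4,5,5-tetramethyl-1,3,2-dioxaborolan-2-yl)-4H-chromen-4-one | COc1ccc(-c2oc3c(B4OC(C)(C)C(C)(C)O4)c(OCOC)c(C)c(OCOC)c3c(=O)c2OC)cc1
F3 | step 10 | 8-hydroxy-3-methoxy-5,7-bis(methoxymethoxy)-2-(4-methoxyphenyl)-6-methyl-4H-chromen-4-one | COc1ccc(-c2oc3c(O)c(OCOC)c(C)c(OCOC)c3c(=O)c2OC)cc1
F4 | step 6 | methyl 2,3,3-trimethoxy-3-(4-methoxyphenyl)propanoate (racemic) | COC(=O)C(OC)C(OC)(OC)c1ccc(OC)cc1
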